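The 5,6-dihydropyran-2-one ring (ring O, C1=O, C2=C3, C4H2, C5H; chain numbering from the lactone carbonyl) is read as propiolic acid laid across a terminal alkene. O, C1, C2 and C3 are HC≡C–CO2H, and C4 and C5 are the CH2=CH end of an allyl group. A chiral cationic gold(I) catalyst joins C3 to C4 and the carboxyl oxygen to C5 in one atom-economical [4+2] annulation that builds the whole lactone and sets C5. The precursor is the protected C4–C26 alkene (7,9-acetonide, 11,15-bis-TBS ether). It is assembled by a one-flask silyl-dithiane linchpin union of two enantiopure epoxides, the larger one cut from C2-symmetric (R,R)-1,2:6,7-diepoxyheptane.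

Key step: step 11

Numbering: C1 = lactone C=O, C5 = ring CH–O, C7/C9/C11/C15 = carbinol carbons, C26 = methyl. The target is (5S,7R,9R,11R,15S): C5, C7, C9 and C11 are all-syn, and C15 lies on the opposite side in the zigzag drawing. TBS = tert-butyldimethylsilyl, TBSO = its oxy group.
Assumption: the sense of induction of the chiral digold catalyst on this alkene cannot be derived from a model. The (R)-ligand is written, and its equally available antipode is used if that one proves to be the matched one.
Assumption: 2-(tert-butyldimethylsilyl)-1,3-dithiane and the Grignard solutions are taken as commercial.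

Step 1
Reactants: 1 hepta-1,6-diene
Product: 2 1,2:6,7-diepoxyheptane (statistical mixture of the R,R/S,S pair and the meso isomer)
Conditions: mCPBA (2.4 equiv), CH2Cl2, 0 °C to rt
Reagents that add atoms: mCPBA, OOC(=O)c1cccc(Cl)c1
Why: Prilezhaev epoxidation of two isolated terminal alkenes is reliable, and its lack of facial selectivity does not matter because step 2 sorts the stereoisomers.

Step 2
Reactants: 2 1,2:6,7-diepoxyheptane (isomer mixture)
Product: 3 (2R,2'R)-2,2'-(propane-1,3-diyl)bis(oxirane)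
Conditions: (R,R)-(salen)Co(III)OAc (1 mol %), H2O (1.1 equiv), THF, 0 °C to rt; distillation
Reagents that add atoms: none
Why: In the Jacobsen hydrolytic kinetic resolution the (R,R)-catalyst hydrolyses (S)-configured terminal oxiranes much faster, so every isomer that holds an (S)-oxirane becomes a polar diol or tetrol and only the (R,R)-diepoxide, which carries the future C11 and C15, should remain, its enantiopurity raised by the double selection.

Step 3
Reactants: 3 (2R,2'R)-2,2'-(propane-1,3-diyl)bis(oxirane); 4 decylmagnesium bromide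
Product: 5 (4S)-1-[(2R)-oxiran-2-yl]pentadecan-4-ol
Conditions: CuI (10 mol %), THF, −40 °C, 3 in excess (2 equiv, surplus recovered); aqueous quench
Reagents that add atoms: none
Why: This copper-catalysed SN2 opening of a terminal epoxide by a Grignard reagent occurs at the CH2 carbon and leaves the stereocentres untouched; the two oxiranes of C2-symmetric 3 are homotopic, so only one mono-adduct can form, and excess 3 at low temperature holds back double addition.

Step 4
Reactants: 5 (4S)-1-[(2R)-oxiran-2-yl]pentadecan-4-ol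
Product: 6 tert-butyldimethyl{[(4S)-1-[(2R)-oxiran-2-yl]pentadecan-4-yl]oxy}silane
Conditions: TBSCl, imidazole, DMF, rt
Reagents that add atoms: TBSCl, CC(C)(C)[Si](C)(C)Cl
Why: Imidazole-promoted silyl ether formation masks the C15 hydroxyl under near-neutral conditions that leave the oxirane intact and remove the risk of tetrahydropyran formation.

Step 5
Reactants: 7 (S)-epichlorohydrin; 8 vinylmagnesium bromide
Product: 9 (2S)-1-chloropent-4-en-2-ol
Conditions: CuI (10 mol %), THF, −78 to −20 °C; aqueous quench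
Reagents that add atoms: none
Why: Copper-catalysed Grignard opening of the epoxide at its CH2 terminus is faster than chloride displacement, and the carbinol stereocentre (future C7) takes no part in it.

Step 6
Reactants: 9 (2S)-1-chloropent-4-en-2-ol
Product: 10 (2S)-2-(prop-2-enyl)oxirane
Conditions: powdered NaOH, Et2O, rt; distillation
Reagents that add atoms: none
Why: Intramolecular Williamson closure of the chlorohydrin displaces chloride at the primary carbon, so the C–O stereocentre is retained.

Step 7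
Reactants: 11 2-(tert-butyldimethylsilyl)-1,3-dithiane; 6 tert-butyldimethyl{[(4S)-1-[(2R)-oxiran-2-yl]pentadecan-4-yl]oxy}silane; 10 (2S)-2-(prop-2-enyl)oxirane
Product: 15 (2S)-1-{2-[(2R,6S)-2,6-bis(TBSO)heptadecyl]-1,3-dithian-2-yl}pent-4-en-2-ol, via lithiated silyl dithiane 12 (not isolated), via lithium alkoxide 13 (not isolated), via relay carbanion 14 (not isolated)
Conditions: 11, t-BuLi, Et2O, −78 to −45 °C; 6, −78 to −25 °C; then 10, HMPA, THF, −78 °C to rt; aqueous quench
Reagents that add atoms: none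
Why: In this three-component linchpin coupling (anion relay chemistry) the dithiane anion opens 6 at C10, HMPA then triggers a 1,4-Brook rearrangement that moves the silyl group to O11 and regenerates a dithiane anion, and this opens 10 at C8, both epoxide stereocentres being carried over unchanged.

Step 8
Reactants: 15 (2S)-1-{2-[(2R,6S)-2,6-bis(TBSO)heptadecyl]-1,3-dithian-2-yl}pent-4-en-2-ol
Product: 16 (4S,8R,12S)-8,12-bis(TBSO)-4-hydroxytricos-1-en-6-one
Conditions: MeI, CaCO3, MeCN/H2O 9:1, 40 °C
Reagents that add atoms: water, O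
Why: In this alkylative dithioacetal hydrolysis S-methylation turns sulfur into a leaving group and water captures the thionium ion, while CaCO3 keeps the medium neutral so that the β-hydroxy ketone, the alkene and the silyl ethers survive.

Step 9
Reactants: 16 (4S,8R,12S)-8,12-bis(TBSO)-4-hydroxytricos-1-en-6-one
Product: 17 (4S,6S,8R,12S)-8,12-bis(TBSO)tricos-1-ene-4,6-diol
Conditions: Et2BOMe, THF/MeOH 4:1, −78 °C; NaBH4; AcOH, then MeOH co-evaporation
Reagents that add atoms: none
Why: In the Narasaka–Prasad reduction boron ties O7 and the C9 carbonyl into a six-membered chelate and external hydride attacks it axially, which sets C9 syn to C7.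

Step 10
Reactants: 17 (4S,6S,8R,12S)-8,12-bis(TBSO)tricos-1-ene-4,6-diol
Product: 18 (4S,6S)-4-(prop-2-enyl)-6-[(2R,6S)-2,6-bis(TBSO)heptadecyl]-2,2-dimethyl-1,3-dioxane
Conditions: Me2C(OMe)2, PPTS (cat), CH2Cl2, rt
Reagents that add atoms: 2,2-dimethoxypropane, COC(C)(C)OC
Why: Acid-catalysed transketalisation turns the syn-1,3-diol into a chair acetonide with both side chains equatorial, and PPTS is too mild to touch the TBS ethers.

Step 11
Reactants: 18 (4S,6S)-4-(prop-2-enyl)-6-[(2R,6S)-2,6-bis(TBSO)heptadecyl]-2,2-dimethyl-1,3-dioxane; 19 propiolic acid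
Product: 21 (6S)-6-({(4R,6S)-6-[(2R,6S)-2,6-bis(TBSO)heptadecyl]-2,2-dimethyl-1,3-dioxan-4-yl}methyl)-5,6-dihydro-2H-pyran-2-one, via alkenylgold lactone 20 (not isolated)
Conditions: (R)-DTBM-SEGPHOS(AuCl)2 (5 mol %), AgSbF6 (10 mol %), 4 Å MS, ClCH2CH2Cl, rt; 19 (3 equiv) added slowly
Reagents that add atoms: none
Why: Proposed new method: the cationic gold(I) centre π-activates 19, the terminal alkene carbon C4 of 18 attacks the conjugate alkyne carbon C3, and the positive charge growing at C5 (cyclopropyl gold carbene or homoallyl cation character) is taken up in the same concerted but asynchronous event by the carboxyl C=O oxygen, after which proton loss gives alkenylgold lactone 20 and protodeauration at C2 releases 21 and the catalyst. The closest known reaction type is the gold(I)-catalysed intermolecular [4+2] annulation of propiolic acids with simple alkenes to α,β-unsaturated δ-lactones, known with net cis addition and with only preliminary enantioselective variants, so the polyoxygenated monosubstituted alkene and the demand for high catalyst-controlled face selectivity are the untested part. The only ring closed is the six-membered lactone, formed as a formal [4+2] of the four-atom unit O=C1–C2≡C3 and the two-atom unit C4=C5, the O–C5 bond closing the six-membered ring onto the cationic carbon. The new stereocentre C5 is controlled by the chiral bisphosphine on gold, which decides which alkene face meets the bound alkyne, while the resident C7 centre, two bonds from the alkene, should add only a weak bias and makes any C5 epimer a separable diastereomer. Regioselectivity (C3 to C4, O to C5) follows from Markovnikov polarisation of the alkene and conjugate polarisation of the alkynoic acid. Chemoselectivity needs the ether oxygens to stay out: O7 and O9 are tied back in the chair acetonide whose allyl arm is equatorial, so neither reaches C5 through an unstrained ring, the silyl ethers are poor nucleophiles, and slow addition of 19 limits its self-addition.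

Step 12
Reactants: 21 (6S)-6-({(4R,6S)-6-[(2R,6S)-2,6-bis(TBSO)heptadecyl]-2,2-dimethyl-1,3-dioxan-4-yl}methyl)-5,6-dihydro-2H-pyran-2-one
Product: 22 (6S)-6-[(2R,4R,6R,10S)-2,4,6,10-tetrahydroxyhenicosyl]-5,6-dihydro-2H-pyran-2-one (target)
Conditions: 48% aq HF, MeCN, 0 °C to rt
Reagents that add atoms: none
Why: In this global deprotection fluoride-driven desilylation removes both TBS ethers and the aqueous acid hydrolyses the acetonide in the same flask, no stereocentre is touched, and the unsaturated lactone tolerates the mildly acidic medium.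

Compound list
1 | hepta-1,6-diene | C=CCCCC=C | starting material
2 | 1,2:6,7-diepoxyheptane, stereoisomer mixture | C1OC1CCCC1CO1 | intermediate
3 | (2R,2'R)-2,2'-(propane-1,3-diyl)bis(oxirane) | C1O[C@@H]1CCC[C@@H]1CO1 | intermediate
4 | decylmagnesium bromide | CCCCCCCCCC[Mg]Br | starting material
5 | (4S)-1-[(2R)-oxiran-2-yl]pentadecan-4-ol | CCCCCCCCCCC[C@H](O)CCC[C@@H]1CO1 | intermediate
6 | tert-butyldimethyl{[(4S)-1-[(2R)-oxiran-2-yl]pentadecan-4-yl]oxy}silane | CCCCCCCCCCC[C@H](O[Si](C)(C)C(C)(C)C)CCC[C@@H]1CO1 | intermediate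
7 | (S)-epichlorohydrin | ClC[C@@H]1CO1 | starting material
8 | vinylmagnesium bromide | C=C[Mg]Br | starting material
9 | (2S)-1-chloropent-4-en-2-ol | ClC[C@@H](O)CC=C | intermediate
10 | (2S)-2-(prop-2-enyl)oxirane | C=CC[C@H]1CO1 | intermediate
11 | 2-(tert-butyldimethylsilyl)-1,3-dithiane | CC(C)(C)[Si](C)(C)C1SCCCS1 | starting material
12 | 2-lithio-2-(tert-butyldimethylsilyl)-1,3-dithiane | CC(C)(C)[Si](C)(C)C1([Li])SCCCS1 | intermediate
13 | lithium (2R,6S)-6-(TBSO)-1-[2-(TBS)-1,3-dithian-2-yl]heptadecan-2-olate | CCCCCCCCCCC[C@H](O[Si](C)(C)C(C)(C)C)CCC[C@@H](O[Li])CC1([Si](C)(C)C(C)(C)C)SCCCS1 | intermediate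
14 | 2-lithio-2-[(2R,6S)-2,6-bis(TBSO)heptadecyl]-1,3-dithiane | CCCCCCCCCCC[C@H](O[Si](C)(C)C(C)(C)C)CCC[C@@H](O[Si](C)(C)C(C)(C)C)CC1([Li])SCCCS1 | intermediate
15 | (2S)-1-{2-[(2R,6S)-2,6-bis(TBSO)heptadecyl]-1,3-dithian-2-yl}pent-4-en-2-ol | CCCCCCCCCCC[C@H](O[Si](C)(C)C(C)(C)C)CCC[C@@H](O[Si](C)(C)C(C)(C)C)CC1(C[C@@H](O)CC=C)SCCCS1 | intermediate
16 | (4S,8R,12S)-8,12-bis(TBSO)-4-hydroxytricos-1-en-6-one | CCCCCCCCCCC[C@H](O[Si](C)(C)C(C)(C)C)CCC[C@@H](O[Si](C)(C)C(C)(C)C)CC(=O)C[C@@H](O)CC=C | intermediate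
17 | (4S,6S,8R,12S)-8,12-bis(TBSO)tricos-1-ene-4,6-diol | CCCCCCCCCCC[C@H](O[Si](C)(C)C(C)(C)C)CCC[C@@H](O[Si](C)(C)C(C)(C)C)C[C@@H](O)C[C@@H](O)CC=C | intermediate
18 | (4S,6S)-4-(prop-2-enyl)-6-[(2R,6S)-2,6-bis(TBSO)heptadecyl]-2,2-dimethyl-1,3-dioxane | CCCCCCCCCCC[C@H](O[Si](C)(C)C(C)(C)C)CCC[C@@H](O[Si](C)(C)C(C)(C)C)C[C@@H]1C[C@H](CC=C)OC(C)(C)O1 | intermediate
19 | propiolic acid | C#CC(=O)O | starting material
20 | C2-aurated lactone (alkenylgold(I) species, phosphine on gold not drawn) | CCCCCCCCCCC[C@H](O[Si](C)(C)C(C)(C)C)CCC[C@@H](O[Si](C)(C)C(C)(C)C)C[C@@H]1C[C@H](C[C@@H]2CC=C([Au])C(=O)O2)OC(C)(C)O1 | intermediate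
21 | (6S)-6-({(4R,6S)-6-[(2R,6S)-2,6-bis(TBSO)heptadecyl]-2,2-dimethyl-1,3-dioxan-4-yl}methyl)-5,6-dihydro-2H-pyran-2-one | CCCCCCCCCCC[C@H](O[Si](C)(C)C(C)(C)C)CCC[C@@H](O[Si](C)(C)C(C)(C)C)C[C@@H]1C[C@H](C[C@@H]2CC=CC(=O)O2)OC(C)(C)O1 | intermediate
22 | (6S)-6-[(2R,4R,6R,10S)-2,4,6,10-tetrahydroxyhenicosyl]-5,6-dihydro-2H-pyran-2-one | CCCCCCCCCCC[C@H](O)CCC[C@@H](O)C[C@@H](O)C[C@@H](O)C[C@@H]1CC=CC(=O)O1 | target

Total step count: 12. Longest linear sequence: 10 (steps 1–4 and 7–12).

Steps most likely to fail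

Risk 1, step 11 (bears the label "Proposed new method:"). Several things may go wrong.
- Face selection at the monosubstituted alkene may be poor.
- The alkene may attack so slowly that self-addition of propiolic acid or formal enyne metathesis takes over.
- The acidic medium may strip the acetonide.

The fallback uses known chemistry, sets out from 18 and returns at 21.
- Ozonolysis (O3, CH2Cl2, −78 °C; PPh3) should give {(4R,6S)-6-[(2R,6S)-2,6-bis(TBSO)heptadecyl]-2,2-dimethyl-1,3-dioxan-4-yl}acetaldehyde F1.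
- Brown allylation with the B-allyldiisopinocampheylborane made from (−)-Ipc2BOMe, which comes from (+)-α-pinene, and allylmagnesium bromide sets C5 under reagent control. It should give (2S)-1-{(4S,6S)-6-[(2R,6S)-2,6-bis(TBSO)heptadecyl]-2,2-dimethyl-1,3-dioxan-4-yl}pent-4-en-2-ol F2.
- Acryloyl chloride/Et3N should give the corresponding prop-2-enoate ester F3.
- Ring-closing metathesis (Grubbs second-generation catalyst, CH2Cl2, reflux) closes C2=C3 and delivers 21.

Risk 2, step 3. Statistical over-addition to the second oxirane may occur, the magnesium alkoxide may cyclise onto the remaining oxirane, or halide may open the epoxide.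

The fallback builds the two stereocentres one after the other instead of from the diepoxide. It sets out from 4 and 7 and returns at 6.
- CuI-catalysed opening of 7 by 4 should give (2S)-1-chlorotridecan-2-ol F4.
- NaOH closes this to (2S)-2-undecyloxirane F5.
- But-3-enylmagnesium bromide/CuI opens the oxirane to (6S)-heptadec-1-en-6-ol F6.
- TBSCl/imidazole gives tert-butyl{[(6S)-heptadec-1-en-6-yl]oxy}dimethylsilane F7.
- mCPBA gives tert-butyldimethyl{[(4S)-1-(oxiran-2-yl)pentadecan-4-yl]oxy}silane as an oxirane epimer pair F8.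
- Hydrolytic kinetic resolution with the (R,R)-(salen)Co catalyst leaves the (R)-oxirane, which is 6.

Risk 3, step 7. The Brook rearrangement may be premature or incomplete, so that the two epoxides are scrambled, or the relay anion may be quenched by a proton.

The fallback gives up the relay and alkylates a plain dithiane twice. It sets out from 6 and returns at 14 and then 15.
- 2-Lithio-1,3-dithiane (n-BuLi, THF) opens 6 to (2R,6S)-6-(TBSO)-1-(1,3-dithian-2-yl)heptadecan-2-ol F9.
- TBSOTf/2,6-lutidine gives 2-[(2R,6S)-2,6-bis(TBSO)heptadecyl]-1,3-dithiane F10.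
- Metalation (t-BuLi, HMPA/THF, −78 °C) gives 14, and addition of 10 gives 15.

Further compounds
F1 | step 11 | {(4R,6S)-6-[(2R,6S)-2,6-bis(TBSO)heptadecyl]-2,2-dimethyl-1,3-dioxan-4-yl}acetaldehyde | CCCCCCCCCCC[C@H](O[Si](C)(C)C(C)(C)C)CCC[C@@H](O[Si](C)(C)C(C)(C)C)C[C@@H]1C[C@H](CC=O)OC(C)(C)O1
F2 | step 11 | (2S)-1-{(4S,6S)-6-[(2R,6S)-2,6-bis(TBSO)heptadecyl]-2,2-dimethyl-1,3-dioxan-4-yl}pent-4-en-2-ol | CCCCCCCCCCC[C@H](O[Si](C)(C)C(C)(C)C)CCC[C@@H](O[Si](C)(C)C(C)(C)C)C[C@@H]1C[C@H](C[C@@H](O)CC=C)OC(C)(C)O1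
F3 | step 11 | (2S)-1-{(4R,6S)-6-[(2R,6S)-2,6-bis(TBSO)heptadecyl]-2,2-dimethyl-1,3-dioxan-4-yl}pent-4-en-2-yl prop-2-enoate | CCCCCCCCCCC[C@H](O[Si](C)(C)C(C)(C)C)CCC[C@@H](O[Si](C)(C)C(C)(C)C)C[C@@H]1C[C@H](C[C@@H](OC(=O)C=C)CC=C)OC(C)(C)O1
F4 | step 3 | (2S)-1-chlorotridecan-2-ol | CCCCCCCCCCC[C@H](O)CCl
F5 | step 3 | (2S)-2-undecyloxirane | CCCCCCCCCCC[C@H]1CO1
F6 | step 3 | (6S)-heptadec-1-en-6-ol | CCCCCCCCCCC[C@H](O)CCCC=C
F7 | step 3 | tert-butyl{[(6S)-heptadec-1-en-6-yl]oxy}dimethylsilane | CCCCCCCCCCC[C@H](O[Si](C)(C)C(C)(C)C)CCCC=C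
F8 | step 3 | tert-butyldimethyl{[(4S)-1-(oxiran-2-yl)pentadecan-4-yl]oxy}silane, both oxirane epimers | CCCCCCCCCCC[C@H](O[Si](C)(C)C(C)(C)C)CCCC1CO1
F9 | step 7 | (2R,6S)-6-(TBSO)-1-(1,3-dithian-2-yl)heptadecan-2-ol | CCCCCCCCCCC[C@H](O[Si](C)(C)C(C)(C)C)CCC[C@@H](O)CC1SCCCS1
F10 | step 7 | 2-[(2R,6S)-2,6-bis(TBSO)heptadecyl]-1,3-dithiane | CCCCCCCCCCC[C@H](O[Si](C)(C)C(C)(C)C)CCC[C@@H](O[Si](C)(C)C(C)(C)C)CC1SCCCS1
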